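The isochromanone is cut so that the lactone atoms C1, O2, C3 and C4 act as a four-atom ester tether joining C8a to C4a, which splits the benzene ring into three alkyne units: C8–C8a, C4a–C5 and C6–C7. One [2+2+2] cycloaddition catalysed by [Rh(cod)2]BF4/BINAP then forms C4a–C8a, C5–C6 and C7–C8 and closes lactone and arene together, with the C3 stereocentre and the free side-chain ketone already in place. The precursor is the 3-(benzyldimethylsilyl)propiolate of (R)-12-hydroxypentadec-14-yn-5-one, a 1,7-diyne whose silyl group marks C8 for later oxidation to the phenol; methoxyacetylene supplies C6–OMe and C7.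

Key step: step 9

Remark on chain length: six methylene groups must separate the carbinol from the ketone, so the alcohol part of the diyne ester is an 11-oxopentadec-1-yn-4-yl (C15) group; a C14 10-oxotetradecynyl ester would lead to the lower homologue of the target.

Assumption: the phosphoric acid catalyst follows the accepted hydrogen-bonded chair model, in which the (R)-catalyst exposes the Re face of an aldehyde; (S)-TRIP is therefore specified for Si-face attack, and the enantiomeric catalyst would be taken if the sense proved opposite.

Atom labels C1–C8a refer to the isochroman-1-one ring of the target. (S)-TRIP is (S)-3,3'-bis(2,4,6-triisopropylphenyl)-1,1'-binaphthyl-2,2'-diyl hydrogen phosphate.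

Step 1
Reactants: 1 cyclooctanone
Product: 2 1-butylcyclooctan-1-ol
Conditions: n-BuLi, CeCl3 (anhydrous), THF, −78 °C; H2O work-up
Reagents that add atoms: n-butyllithium, [Li]CCCC
Why: Organocerium 1,2-addition, in which the weakly basic, oxophilic butylcerium reagent should add to the easily enolised medium-ring ketone where a plain organolithium or Grignard reagent partly enolises or reduces it.

Step 2
Reactants: 2 1-butylcyclooctan-1-ol
Product: 3 (Z)-1-butylcyclooct-1-ene
Conditions: TsOH·H2O (cat.), toluene, reflux, Dean–Stark trap
Reagents that add atoms: none
Why: Acid-catalysed E1 dehydration under thermodynamic control, which should favour the endocyclic trisubstituted olefin because an sp2 pair inside the eight-membered ring relieves transannular strain and any exocyclic isomer equilibrates into it.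

Step 3
Reactants: 3 (Z)-1-butylcyclooct-1-ene
Product: 5 8-oxododecanal, via secondary ozonide 4 (not isolated)
Conditions: O3, CH2Cl2, −78 °C; then PPh3, −78 °C to rt
Reagents that add atoms: ozone, [O-][O+]=O
Why: Ozonolysis with reductive work-up (Criegee cycloaddition, cycloreversion and recombination, then phosphine reduction of the ozonide) cleaves the only olefin and unveils the butyl ketone and the aldehyde six methylenes apart in one operation.

Step 4
Reactants: 5 8-oxododecanal; 6 allenylboronic acid pinacol ester
Product: 8 (R)-12-hydroxypentadec-14-yn-5-one, via pinacol borate ester 7 (not isolated)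
Conditions: (S)-TRIP (10 mol%), 4 Å MS, toluene, −30 °C; then aq. NaHCO3
Reagents that add atoms: none
Why: Chiral phosphoric acid-catalysed asymmetric allenylboration (SE2' propargylation) through a closed six-membered transition state in which the acid hydrogen-bonds the boronate oxygen and the formyl hydrogen and exposes the Si face of the aldehyde, which should set the carbinol carbon (future C3) as (R), while the ketone does not react with the allenylboronate; the enantiomeric purity of 8 is to be checked before it is carried on.

Step 5
Reactants: 9 benzylchlorodimethylsilane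
Product: 10 benzyl(ethynyl)dimethylsilane
Conditions: ethynylmagnesium bromide (0.5 M in THF, 1.3 equiv), THF, 0 °C to rt
Reagents that add atoms: ethynylmagnesium bromide, C#C[Mg]Br
Why: Nucleophilic substitution at silicon by the alkynyl Grignard reagent, in which chloride is the only leaving group and the benzyl–silicon bond is inert.

Step 6
Reactants: 10 benzyl(ethynyl)dimethylsilane
Product: 12 3-(benzyldimethylsilyl)propiolic acid, via lithium silylacetylide 11 (not isolated)
Conditions: n-BuLi (1.0 equiv), THF, −78 °C; CO2 (g), −78 to 0 °C; cold 1 M HCl
Reagents that add atoms: carbon dioxide, O=C=O; n-butyllithium, [Li]CCCC (lithium of 11 only)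
Why: Deprotonation of the terminal alkyne, by far the most acidic C–H, and carboxylation of the lithium acetylide with CO2, the silicon–alkyne bond being stable to a brief cold acidic work-up.

Step 7
Reactants: 8 (R)-12-hydroxypentadec-14-yn-5-one; 12 3-(benzyldimethylsilyl)propiolic acid
Product: 13 (R)-11-oxopentadec-1-yn-4-yl 3-(benzyldimethylsilyl)propiolate
Conditions: DCC, DMAP (5 mol%), CH2Cl2, −20 to 0 °C
Reagents that add atoms: none
Why: Steglich esterification acylates the secondary alcohol with retention because the carbinol C–O bond is never broken, and the low temperature with little DMAP limits conjugate addition to the ynoate.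

Step 8
Reactants: 14 chloroacetaldehyde dimethyl acetal
Product: 16 methoxyacetylene, via sodium methoxyacetylide 15 (not isolated)
Conditions: NaNH2 (3.1 equiv), liq. NH3, −33 °C; NH3 evaporated; cold sat. aq. NaCl, −70 °C; distilled (bp ca. 23 °C) into a −78 °C trap, kept as a cold CH2Cl2 solution
Reagents that add atoms: sodium amide, [Na+].[NH2-] (sodium of 15 only)
Why: Twofold base-induced elimination (loss of methanol, then of HCl) from the chloroacetal gives the ynol ether, which is held as its sodium acetylide until the cold aqueous quench and is used at once because it is volatile and acid-sensitive.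

Step 9
Reactants: 13 (R)-11-oxopentadec-1-yn-4-yl 3-(benzyldimethylsilyl)propiolate; 16 methoxyacetylene
Product: 17 (R)-8-(benzyldimethylsilyl)-6-methoxy-3-(7-oxoundecyl)isochroman-1-one
Conditions: [Rh(cod)2]BF4 (5 mol%), rac-BINAP (5 mol%), CH2Cl2, H2 (1 atm, 30 min) then Ar; 13 (0.02 M), 16 (3 equiv, cold CH2Cl2 solution) added over 6 h, rt
Reagents that add atoms: none
Why: The cationic monovalent rhodium–BINAP fragment binds both alkynes of 13 and couples them oxidatively to a rhodacyclopentadiene (C4a–C8a bond), methoxyacetylene then inserts, and C–C reductive elimination releases the arene (C5–C6 and C7–C8 bonds) and the catalyst. The closest known reaction type is the rhodium-catalysed [2+2+2] cycloaddition of ester-linked diynes with terminal alkynes, in which alkynyl ethers and silyl-capped alkynes have each been used as partners. The lactone ring closes in the intramolecular alkyne–alkyne coupling across the four-atom ester tether (a six-membered ring annulated to the rhodacycle), and the benzene ring closes by insertion of the third alkyne followed by reductive elimination. No stereocentre is created, so the ligand may be racemic, and C3 is only carried through in the tether. The step needs one orientation of the ynol ether: its electron-rich CH terminus should pair with the electrophilic ynoate β-carbon C8 and its oxygen-bearing carbon should avoid the bulky SiMe2Bn group, so that OMe lands on C6 next to the unsubstituted C5. Co-trimerisation of the ynoate with two molecules of 16 is held back by keeping 16 at a low stationary concentration, while the tether makes the wanted coupling intramolecular.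

Step 10
Reactants: 17 (R)-8-(benzyldimethylsilyl)-6-methoxy-3-(7-oxoundecyl)isochroman-1-one
Product: 19 (R)-8-hydroxy-6-methoxy-3-(7-oxoundecyl)isochroman-1-one (target CNP0318815.1), via aryldimethylsilanol 18 (not isolated)
Conditions: TBAF·3H2O, THF, 0 °C, 15 min; then KHCO3, 30% H2O2, MeOH, rt to 40 °C; aq. Na2S2O3, then dilute HCl
Reagents that add atoms: hydrogen peroxide, OO; water, O (silanol oxygen of 18 only)
Why: Tamao–Fleming oxidation, in which fluoride expels the benzyl group from silicon as toluene and peroxide attack on silicon followed by 1,2-migration of the aryl group from silicon to oxygen should give the phenol exactly where silicon sat, while the bicarbonate-buffered peroxide leaves the ketone untouched and the final acidification recloses any opened lactone.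

Compound list

1 | cyclooctanone | O=C1CCCCCCC1 | starting material
2 | 1-butylcyclooctan-1-ol | CCCCC1(O)CCCCCCC1 | intermediate
3 | (Z)-1-butylcyclooct-1-ene | CCCC/C1=C/CCCCCC1 | intermediate
4 | 1-butyl-9,10,11-trioxabicyclo[6.2.1]undecane (secondary ozonide, racemic) | CCCCC12CCCCCCC(OO1)O2 | intermediate (not isolated)
5 | 8-oxododecanal | CCCCC(=O)CCCCCCC=O | intermediate
6 | allenylboronic acid pinacol ester | C=C=CB1OC(C)(C)C(C)(C)O1 | starting material
7 | 4,4,5,5-tetramethyl-2-{[(R)-11-oxopentadec-1-yn-4-yl]oxy}-1,3,2-dioxaborolane | C#CC[C@H](OB1OC(C)(C)C(C)(C)O1)CCCCCCC(=O)CCCC | intermediate (not isolated)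
8 | (R)-12-hydroxypentadec-14-yn-5-one | C#CC[C@H](O)CCCCCCC(=O)CCCC | intermediate
9 | benzylchlorodimethylsilane | C[Si](C)(Cl)Cc1ccccc1 | starting material
10 | benzyl(ethynyl)dimethylsilane | C#C[Si](C)(C)Cc1ccccc1 | intermediate
11 | lithium [benzyl(dimethyl)silyl]acetylide | [Li]C#C[Si](C)(C)Cc1ccccc1 | intermediate (not isolated)
12 | 3-(benzyldimethylsilyl)propiolic acid | OC(=O)C#C[Si](C)(C)Cc1ccccc1 | intermediate
13 | (R)-11-oxopentadec-1-yn-4-yl 3-(benzyldimethylsilyl)propiolate | C#CC[C@@H](CCCCCCC(=O)CCCC)OC(=O)C#C[Si](C)(C)Cc1ccccc1 | intermediate
14 | chloroacetaldehyde dimethyl acetal | COC(CCl)OC | starting material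
15 | sodium methoxyacetylide | [Na+].[C-]#COC | intermediate (not isolated)
16 | methoxyacetylene | COC#C | intermediate
17 | (R)-8-(benzyldimethylsilyl)-6-methoxy-3-(7-oxoundecyl)isochroman-1-one | CCCCC(=O)CCCCCC[C@@H]1Cc2cc(OC)cc([Si](C)(C)Cc3ccccc3)c2C(=O)O1 | intermediate
18 | (R)-8-(hydroxydimethylsilyl)-6-methoxy-3-(7-oxoundecyl)isochroman-1-one | CCCCC(=O)CCCCCC[C@@H]1Cc2cc(OC)cc([Si](C)(C)O)c2C(=O)O1 | intermediate (not isolated)
19 | (R)-8-hydroxy-6-methoxy-3-(7-oxoundecyl)isochroman-1-one | CCCCC(=O)CCCCCC[C@@H]1Cc2cc(OC)cc(O)c2C(=O)O1 | target

Total step count: 10.
Longest linear sequence: 7 steps (steps 1, 2, 3, 4, 7, 9 and 10, from cyclooctanone).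

Steps most likely to fail

1. Step 9. The ynol ether may insert in the reverse orientation and put the methoxy group next to silicon. Compound 16 may be consumed by homo-oligomerisation, or by co-trimerisation of two of its molecules with the ynoate before the tethered alkyne engages. Turnover may be slow because the ester must adopt its less favoured conformation to cyclise. The fallback sets out from 8 and comes back to the route at 19; it builds the arene by a Diels–Alder reaction instead of a metal-catalysed cycloaddition. Alcohol 8 is silylated (TBSCl, imidazole, DMF) to (R)-12-[(tert-butyldimethylsilyl)oxy]pentadec-14-yn-5-one F1. Oxidative methoxycarbonylation of the terminal alkyne (PdCl2 cat., CuCl2, NaOAc, CO 1 atm, MeOH, rt), which tolerates the ketone, gives methyl (R)-5-[(tert-butyldimethylsilyl)oxy]-12-oxohexadec-2-ynoate F2. Heating F2 with 1-methoxy-1,3-bis(trimethylsilyloxy)buta-1,3-diene (xylene, 120–140 °C) and then with HCl in MeOH should give (R)-6,8-dihydroxy-3-(7-oxoundecyl)isochroman-1-one F3. The nucleophilic CH2 terminus of the diene bonds to the ynoate β-carbon, so the two oxygens land ortho and para to the ester carbon, that is on C8 and C6. The acid removes the silyl groups, aromatises the adduct and closes the lactone. Methylation with MeI (1.1 equiv) and K2CO3 in acetone should occur only at the C6 phenol, because the C8 hydroxyl is hydrogen-bonded to the lactone carbonyl, and gives 19.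

2. Step 10. Fluoride may cleave the aryl–silicon bond (protodesilylation at the carbon ortho to the lactone carbonyl) in competition with loss of the benzyl group, or the aryl migration to oxygen may be sluggish. The fallback sets out from 17 and comes back at 19; it turns the failure product into the target by directed C–H oxidation. Deliberate protodesilylation (TBAF·3H2O, DMF, 70 °C) gives (R)-6-methoxy-3-(7-oxoundecyl)isochroman-1-one F4. Ester-directed ortho C–H hydroxylation ([RuCl2(p-cymene)]2 cat., K2S2O8, CF3CO2H/(CF3CO)2O, 80 °C, aqueous work-up) should then oxygenate C8, the only C–H ortho to the coplanar lactone carbonyl, and give 19.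

3. Step 4. Facial discrimination may be incomplete for an unbranched aliphatic aldehyde, so that the enantiomeric purity of 8 is eroded. The fallback sets out from 5 and comes back at 8; it replaces asymmetric induction by resolution. Barbier propargylation (Zn, propargyl bromide, THF/sat. aq. NH4Cl, 0 °C) attacks only the aldehyde and gives racemic 12-hydroxypentadec-14-yn-5-one F5. Acylation with immobilised Candida antarctica lipase B and vinyl acetate in MTBE at rt should, by the usual size rule for lipases (slim propargyl as the medium group, long chain as the large group), convert the (S)-enantiomer into (S)-11-oxopentadec-1-yn-4-yl acetate F6. Unreacted (R)-8 is separated by chromatography. The same acylation can polish scalemic 8 from step 4 by consuming its minor enantiomer.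

Further compounds

F1 | step 9 | (R)-12-[(tert-butyldimethylsilyl)oxy]pentadec-14-yn-5-one | C#CC[C@H](O[Si](C)(C)C(C)(C)C)CCCCCCC(=O)CCCC
F2 | step 9 | methyl (R)-5-[(tert-butyldimethylsilyl)oxy]-12-oxohexadec-2-ynoate | COC(=O)C#CC[C@H](O[Si](C)(C)C(C)(C)C)CCCCCCC(=O)CCCC
F3 | step 9 | (R)-6,8-dihydroxy-3-(7-oxoundecyl)isochroman-1-one | CCCCC(=O)CCCCCC[C@@H]1Cc2cc(O)cc(O)c2C(=O)O1
F4 | step 10 | (R)-6-methoxy-3-(7-oxoundecyl)isochroman-1-one | CCCCC(=O)CCCCCC[C@@H]1Cc2cc(OC)ccc2C(=O)O1
F5 | step 4 | racemic 12-hydroxypentadec-14-yn-5-one | C#CCC(O)CCCCCCC(=O)CCCC
F6 | step 4 | (S)-11-oxopentadec-1-yn-4-yl acetate | C#CC[C@@H](OC(C)=O)CCCCCCC(=O)CCCC
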